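Ring A is built last. Its C5–C6–C7–C8 edge, oxygenated at C5 and C7 and prenylated at C8, is a γ-prenylated acetoacetate in disguise. C4a–C8a is the enol-ether C5=C6 bond (pyranone numbering) of a 2-aryl-2,3-dihydro-4-pyranone that already holds O1, C4=O and the (S)-C2 centre. The key step joins a 1-methoxy-1,3-bis(silyloxy)diene to the 5-phenylsulfinyl derivative of that pyranone by [4+2] cycloaddition, forming C8–C8a and C4a–C5. Loss of PhSOH, methanol and the silyl groups in the same flask aromatises the adduct to the free 5,7-diol with prenyl locked at C8. C2 comes from a catalytic asymmetric hetero-Diels–Alder reaction of 2,2-dimethylchroman-6-carbaldehyde.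

Key step: step 9

Assumption: the catalyst from (S)-BINOL and Ti(OiPr)4 is taken to leave the Si face of aryl aldehyde 4 open to the diene (Si attack gives S); the configuration of 7 would be verified by CD or rotation against known 2-aryl analogues, and the antipodal ligand used if the sign were opposite.
Numbering: pyranone numbering (O1, aryl on C2, C4=O, C5=C6) is used for 7–10 and flavanone numbering for 15–17.

Step 1
Reactants: 1 4-hydroxybenzaldehyde; 2 prenyl bromide (1-bromo-3-methylbut-2-ene)
Product: 3 4-hydroxy-3-(3-methylbut-2-enyl)benzaldehyde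
Conditions: KOH (1 equiv), H2O, rt, 24 h
Reagents that add atoms: none
Why: In water the phenoxide oxygen is tied up by hydrogen bonding, so the ambident anion is alkylated by the primary allylic bromide to a useful extent at the free ortho carbon (para is blocked by the formyl group) in a known phenoxide C-prenylation (SN2), and the O-prenyl ether and recovered 1 are removed by base extraction and chromatography.

Step 2
Reactants: 3 4-hydroxy-3-(3-methylbut-2-enyl)benzaldehyde
Product: 4 2,2-dimethylchroman-6-carbaldehyde
Conditions: p-TsOH·H2O (10 mol %), toluene, 80 °C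
Reagents that add atoms: none
Why: Markovnikov protonation of the trisubstituted olefin gives a tertiary cation that the neighbouring phenol oxygen captures in a 6-endo cycloetherification, the standard acid-catalysed conversion of ortho-prenylphenols into 2,2-dimethylchromans, which the aldehyde tolerates.

Step 3
Reactants: 4 2,2-dimethylchroman-6-carbaldehyde; 5 Danishefsky diene (trans-1-methoxy-3-trimethylsilyloxybuta-1,3-diene)
Product: 7 (S)-2-(2,2-dimethylchroman-6-yl)-2,3-dihydro-4H-pyran-4-one, via silyl aldol adduct 6 (not isolated)
Conditions: (S)-BINOL (20 mol %), Ti(OiPr)4 (10 mol %), 4 Å MS, Et2O, −20 °C; then CF3CO2H, CH2Cl2, 0 °C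
Reagents that add atoms: none
Why: This is the enantioselective hetero-Diels–Alder reaction in its Mukaiyama-aldol/cyclisation variant, well established for aryl aldehydes including 4-alkoxy ones: the BINOL–titanium Lewis acid shields the Re face of the bound aldehyde, so the diene terminus attacks the Si face and sets C2 as S in 6, and CF3CO2H then closes the ring by oxa-Michael addition and loss of methanol without touching the C2–O bond; the ee would be checked by HPLC on a chiral phase and raised by recrystallisation if needed.

Step 4
Reactants: 7 (S)-2-(2,2-dimethylchroman-6-yl)-2,3-dihydro-4H-pyran-4-one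
Product: 9 (S)-2-(2,2-dimethylchroman-6-yl)-5-(phenylthio)-2,3-dihydro-4H-pyran-4-one, via chloro sulfide adduct 8 (not isolated)
Conditions: PhSCl (made from PhSH and NCS, CH2Cl2, 0 °C), CH2Cl2, −40 → 0 °C; then Et3N (1.2 equiv), 0 °C
Reagents that add atoms: benzenesulfenyl chloride, ClSc1ccccc1 (generated from thiophenol, Sc1ccccc1, and N-chlorosuccinimide)
Why: This is an electrophilic α-sulfenylation of a β-alkoxy enone by addition–elimination: C5 is the nucleophilic carbon of the vinylogous ester, PhSCl adds across C5=C6 to the α-chloro ether 8 without releasing HCl, and the amine removes the doubly activated C5–H and expels chloride under conditions too mild and too cold to enolise C3 and open the ring, so C2 stays S.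

Step 5
Reactants: 9 (S)-2-(2,2-dimethylchroman-6-yl)-5-(phenylthio)-2,3-dihydro-4H-pyran-4-one
Product: 10 (2S)-2-(2,2-dimethylchroman-6-yl)-5-(phenylsulfinyl)-2,3-dihydro-4H-pyran-4-one (both configurations at sulfur)
Conditions: mCPBA (1.0 equiv), CH2Cl2, −78 → −30 °C; aq NaHCO3 wash
Reagents that add atoms: mCPBA, O=C(OO)c1cccc(Cl)c1
Why: This is a chemoselective sulfide-to-sulfoxide oxidation with one equivalent of peracid in the cold, where sulfur reacts far faster than the acceptor-substituted enol ether or the arene and the second oxidation is slow; the sulfur stereocentre is left uncontrolled because it is lost in step 9.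

Step 6
Reactants: 11 methyl acetoacetate; 2 prenyl bromide
Product: 12 methyl 7-methyl-3-oxooct-6-enoate
Conditions: NaH, THF, 0 °C; n-BuLi, 0 °C; 2, 0 °C → rt; then 1 M HCl
Reagents that add atoms: none
Why: In this γ-alkylation of the acetoacetate dianion (Weiler alkylation) the more basic terminal carbanion alone attacks the allylic bromide (SN2), giving the known chain-extended β-keto ester.

Step 7
Reactants: 12 methyl 7-methyl-3-oxooct-6-enoate
Product: 13 methyl 7-methyl-3-(trimethylsilyloxy)octa-2,6-dienoate
Conditions: Me3SiCl, Et3N, toluene, rt; filtration under argon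
Reagents that add atoms: chlorotrimethylsilane, C[Si](C)(C)Cl
Why: This is the standard O-silylation of the enol of a β-keto ester under soft enolisation, the first half of the usual preparation of Chan-type 1,3-bis(silyloxy)dienes, and the enol ether geometry has no consequence.

Step 8
Reactants: 13 methyl 7-methyl-3-(trimethylsilyloxy)octa-2,6-dienoate
Product: 14 1-methoxy-7-methyl-1,3-bis(trimethylsilyloxy)octa-1,3,6-triene (used crude and fresh)
Conditions: LiN(iPr)2, THF, −78 °C; Me3SiCl, −78 → 20 °C; pentane, filtration under argon
Reagents that add atoms: chlorotrimethylsilane, C[Si](C)(C)Cl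
Why: Kinetic γ-deprotonation of the silyloxy enoate gives the extended ester dienolate, which Me3SiCl traps on oxygen, a route well tried for 4-alkyl and 4-allyl congeners; the remote trisubstituted olefin is inert and both diene geometries lead to the same arene.

Step 9
Reactants: 10 (2S)-2-(2,2-dimethylchroman-6-yl)-5-(phenylsulfinyl)-2,3-dihydro-4H-pyran-4-one; 14 1-methoxy-7-methyl-1,3-bis(trimethylsilyloxy)octa-1,3,6-triene
Product: 17 (2S)-euchrenone a16, via sulfinyl cycloadduct 15 (not isolated), via cyclohexadiene ketal 16 (not isolated)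
Conditions: 14 (2.5 equiv; the surplus also scavenges PhSOH), toluene, 0 → 25 °C, then 70 °C; then 1 M aq HCl, THF, 0 °C
Reagents that add atoms: none
Why: Proposed new method: the C4 carbonyl and the C5 sulfinyl group together lower the LUMO of the C5=C6 enol-ether bond of 10 and make C6 its electrophilic end, while the largest HOMO coefficient of 14 lies on the prenyl-bearing terminus, so a normal-demand, highly asynchronous [4+2] cycloaddition forms C8–C8a and C4a–C5 and gives 15. The single new ring, the six-membered carbocycle that becomes ring A, closes either in this concerted way or, at the stepwise limit, by Mukaiyama–Michael addition followed by 6-(enolexo)-exo-trig attack of the α-sulfinyl enolate carbon on the silylated ester carbon, and both paths give the same skeleton. The closest known reaction type is the regiocontrolled Diels–Alder/aromatisation of 1-alkoxy-1,3-bis(silyloxy)dienes with sulfinyl- or halo-quinones, together with cycloadditions of 2-sulfinylcycloalkenones followed by sulfoxide elimination, but a 5-sulfinyl-2,3-dihydro-4-pyranone has not served as the dienophile. Of the new stereocentres, C4a and C8a are tied cis by suprafacial addition to the ring olefin, C5 and C8 follow the endo/exo mode and the diene geometry, the face is biased by the C2 aryl and sulfinyl groups, and none of this needs control because all four are erased on aromatisation while C2 is never touched. The cis fusion places the sulfinyl group syn to C8a–H, its only β-hydrogen, so warming expels PhSOH by syn elimination to give 16 with O1 still attached, and dilute acid then collapses the C5 methyl silyl ketal to the ketone, frees the 7-OH and allows C8–H to tautomerise to the phenol 17. The selectivities needed are the orientation (prenyl at C8, not C6), secured by the polarity match between the γ-terminus of 14 and C6 of 10, and [4+2] in place of the Lewis-acid-type [3+3] mode of such dienes, secured by the absence of Lewis acid and base, which also protects C2 from retro-oxa-Michael racemisation and the prenyl group from cyclisation.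

Compound list
1 | 4-hydroxybenzaldehyde | O=Cc1ccc(O)cc1 | starting material
2 | prenyl bromide (1-bromo-3-methylbut-2-ene) | CC(C)=CCBr | starting material
3 | 4-hydroxy-3-(3-methylbut-2-enyl)benzaldehyde | CC(C)=CCc1cc(C=O)ccc1O | intermediate
4 | 2,2-dimethylchroman-6-carbaldehyde | CC1(C)CCc2cc(C=O)ccc2O1 | intermediate
5 | Danishefsky diene, trans-1-methoxy-3-trimethylsilyloxybuta-1,3-diene | CO/C=C/C(=C)O[Si](C)(C)C | starting material
6 | silyl aldol adduct, (1E,5S)-5-(2,2-dimethylchroman-6-yl)-1-methoxy-5-(trimethylsilyloxy)pent-1-en-3-one (not isolated) | CO/C=C/C(=O)C[C@H](O[Si](C)(C)C)c1ccc2c(c1)CCC(C)(C)O2 | intermediate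
7 | (S)-2-(2,2-dimethylchroman-6-yl)-2,3-dihydro-4H-pyran-4-one | O=C1C=CO[C@H](c2ccc3c(c2)CCC(C)(C)O3)C1 | intermediate
8 | chloro sulfide adduct, tetrahydropyran-4-one with Cl on C6 and SPh on C5, aryl-bearing carbon S, mixture at C5 and C6 (not isolated) | O=C1C(Sc2ccccc2)C(Cl)O[C@H](c2ccc3c(c2)CCC(C)(C)O3)C1 | intermediate
9 | (S)-2-(2,2-dimethylchroman-6-yl)-5-(phenylthio)-2,3-dihydro-4H-pyran-4-one | O=C1C(Sc2ccccc2)=CO[C@H](c2ccc3c(c2)CCC(C)(C)O3)C1 | intermediate
10 | (2S)-2-(2,2-dimethylchroman-6-yl)-5-(phenylsulfinyl)-2,3-dihydro-4H-pyran-4-one, both configurations at sulfur | O=C1C(S(=O)c2ccccc2)=CO[C@H](c2ccc3c(c2)CCC(C)(C)O3)C1 | intermediate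
11 | methyl acetoacetate | COC(=O)CC(C)=O | starting material
12 | methyl 7-methyl-3-oxooct-6-enoate | COC(=O)CC(=O)CCC=C(C)C | intermediate
13 | methyl 7-methyl-3-(trimethylsilyloxy)octa-2,6-dienoate | COC(=O)C=C(O[Si](C)(C)C)CCC=C(C)C | intermediate
14 | 1-methoxy-7-methyl-1,3-bis(trimethylsilyloxy)octa-1,3,6-triene | COC(O[Si](C)(C)C)=CC(O[Si](C)(C)C)=CCC=C(C)C | intermediate
15 | sulfinyl cycloadduct, (2S)-2-(2,2-dimethylchroman-6-yl)-5-methoxy-8-prenyl-4a-(phenylsulfinyl)-5,7-bis(trimethylsilyloxy)-2,3,4a,5,8,8a-hexahydrochromen-4-one, cis-fused, mixture at C4a, C5, C8, C8a and S (not isolated) | CC(C)=CCC1C(O[Si](C)(C)C)=CC(OC)(O[Si](C)(C)C)C2(S(=O)c3ccccc3)C1O[C@H](c1ccc3c(c1)CCC(C)(C)O3)CC2=O | intermediate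
16 | cyclohexadiene ketal, (2S)-2-(2,2-dimethylchroman-6-yl)-5-methoxy-8-prenyl-5,7-bis(trimethylsilyloxy)-2,3,5,8-tetrahydrochromen-4-one, mixture at C5 and C8 (not isolated) | CC(C)=CCC1C(O[Si](C)(C)C)=CC(OC)(O[Si](C)(C)C)C2=C1O[C@H](c1ccc3c(c1)CCC(C)(C)O3)CC2=O | intermediate
17 | (2S)-euchrenone a16, (2S)-2-(2,2-dimethylchroman-6-yl)-5,7-dihydroxy-8-(3-methylbut-2-enyl)chroman-4-one | CC(C)=CCc1c(O)cc(O)c2c1O[C@H](c1ccc3c(c1)CCC(C)(C)O3)CC2=O | target

Total step count: 9.
Longest linear sequence: 6 steps (1, 2, 3, 4, 5, 9). The diene arm (6, 7, 8) joins at step 9.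

Steps most likely to fail

1. Step 9 (bears the label "Proposed new method:"). Four things may go wrong.
- The donor oxygen on C6 may leave the dienophile too unreactive below the temperature at which 14 decomposes.
- Silyl transfer from 14 to the sulfinyl oxygen may open a Pummerer-type channel.
- The Michael stage may be followed by β-elimination of O1 (opening of ring C) in place of ring closure.
- Sulfur electrophiles derived from PhSOH may attack the electron-rich ring A.

The fallback uses known chemistry only, sets out from 4 and 2 and rejoins the route at 17. Commercial 2,4,6-trihydroxyacetophenone is C-prenylated with 2 (aq KOH) to 2,4,6-trihydroxy-3-prenylacetophenone F1. MOMCl and iPr2NEt cap the 4-OH and the less hindered 6-OH, leaving the chelated hydroxyl beside the prenyl group free, in 2-hydroxy-4,6-bis(methoxymethoxy)-3-prenylacetophenone F2. Claisen–Schmidt condensation with 4 (KOH, EtOH) gives the 2'-hydroxychalcone F3. Since its only free phenol lies next to the prenyl group, oxa-Michael closure (NaOAc, EtOH, reflux) can only give the 8-prenyl isomer, the racemic bis-MOM flavanone F4. Preparative HPLC on a polysaccharide chiral phase delivers the (S)-bis-MOM flavanone F5, and dilute HCl in MeOH removes both acetals to give 17.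

2. Step 4. The deactivated enol ether may attack PhSCl too slowly. Traces of acid may ionise the 4-alkoxybenzylic C2–O1 bond and erode the ee. The electron-rich chroman ring may be sulfenylated in competition. The fallback replaces electrophilic sulfenylation by halogenation and cross-coupling, sets out from 7 and rejoins at 9. α-Iodination (I2, pyridine, CH2Cl2) gives the (S)-5-iodo-dihydropyranone F6. Palladium-catalysed C–S coupling with PhSH (Pd2(dba)3, Xantphos, iPr2NEt, dioxane, 80 °C) then gives 9, whose ee would be rechecked.

3. Step 1. O-alkylation and double alkylation of the ambident phenoxide may outrun ortho C-alkylation, so that too little 3 is obtained. The fallback builds the pyran ring by sigmatropic chemistry, sets out from 1 and rejoins at 4, bypassing 3. O-alkylation with 3-chloro-3-methylbut-1-yne (DBU, CuCl2 cat., MeCN, 0 °C) gives the aryl propargyl ether F7. Heating in N,N-diethylaniline (about 190 °C) triggers propargyl Claisen rearrangement, 1,5-hydrogen shift and oxa-6π electrocyclisation to 2,2-dimethyl-2H-chromene-6-carbaldehyde F8. Hydrogenation of the styrene-type olefin (H2, 1 atm, Pd/C, EtOAc, stopped after one equivalent) gives 4.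

Further compounds
F1 | step 9 | 1-[2,4,6-trihydroxy-3-(3-methylbut-2-enyl)phenyl]ethanone | CC(=O)c1c(O)cc(O)c(CC=C(C)C)c1O
F2 | step 9 | 1-[2-hydroxy-4,6-bis(methoxymethoxy)-3-(3-methylbut-2-enyl)phenyl]ethanone | CC(=O)c1c(OCOC)cc(OCOC)c(CC=C(C)C)c1O
F3 | step 9 | (E)-3-(2,2-dimethylchroman-6-yl)-1-[2-hydroxy-4,6-bis(methoxymethoxy)-3-(3-methylbut-2-enyl)phenyl]prop-2-en-1-one | COCOc1cc(OCOC)c(C(=O)/C=C/c2ccc3c(c2)CCC(C)(C)O3)c(O)c1CC=C(C)C
F4 | step 9 | racemic 2-(2,2-dimethylchroman-6-yl)-5,7-bis(methoxymethoxy)-8-(3-methylbut-2-enyl)chroman-4-one | COCOc1cc(OCOC)c2c(c1CC=C(C)C)OC(c1ccc3c(c1)CCC(C)(C)O3)CC2=O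
F5 | step 9 | (2S)-2-(2,2-dimethylchroman-6-yl)-5,7-bis(methoxymethoxy)-8-(3-methylbut-2-enyl)chroman-4-one | COCOc1cc(OCOC)c2c(c1CC=C(C)C)O[C@H](c1ccc3c(c1)CCC(C)(C)O3)CC2=O
F6 | step 4 | (S)-2-(2,2-dimethylchroman-6-yl)-5-iodo-2,3-dihydro-4H-pyran-4-one | O=C1C(I)=CO[C@H](c2ccc3c(c2)CCC(C)(C)O3)C1
F7 | step 1 | 4-[(2-methylbut-3-yn-2-yl)oxy]benzaldehyde | C#CC(C)(C)Oc1ccc(C=O)cc1
F8 | step 1 | 2,2-dimethyl-2H-chromene-6-carbaldehyde | CC1(C)C=Cc2cc(C=O)ccc2O1
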